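The numbers of this flask were chosen freely; the run is a simulation.

Give the flask 6.0 min, and ask where one molecule of starting complex stands by then.

starting complex 0.050 M (fed, over 15 s); leaving ligand 0.0500 M; gas 21 mM (held); time 6.0 min

    starting complex + incoming ligand ⇌ leaving ligand + complex with one exchanged (K1 = 3.9, k1 = 4.3 /M/s)
    complex with one exchanged + incoming ligand ⇌ leaving ligand + complex with two exchanged (K2 = 0.38, k2 = 1.8 /M/s)
    complex with two exchanged + incoming ligand ⇌ leaving ligand + complex with three exchanged (K3 = 3.2, k3 = 3.2 /M/s)
    gas ⇌ incoming ligand, rate k4*(csat - [incoming ligand]) (k4 = 11 /s, csat = 21 mM)
    complex with one exchanged ⇌ isomer of the product (K5 = 13, k5 = 0.25 /s)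

* which holds at 6.0 min: what has brought the reaction to rest, or that it has not come to rest (forward and back rates have come level / all of the starting complex has reacted / it is still moving)
* the complex with one exchanged standing at 6.0 min, as a percentage of the starting complex charged

- at the start none of incoming ligand is dissolved
- the reaction counts as stopped when no species that holds the starting complex changes by six tenths of a point or more over the second half of the time
- run time (flask): 6.0 min

Start with a bench rule: a fast reversible side step keeps its own balance. The fifth step qualifies, because the forward half-life of complex with one exchanged by that step is 2.8 s, shorter than 6.0 min. Follow the molecule inside the pair, complex with one exchanged and isomer of the product. It stands as complex with one exchanged at odds of one to 13.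

share of the pair = one / 14.0 = 7.14%

Now find the border. The rule counts the whole charge as pair, so ask about the earlier fork. Gas transfer has a half-life of 0.0630 s, shorter than the 3.22 s that incoming ligand has by the forward first step with the whole charge counted at once. So take c incoming ligand as 21 mM. Each molecule entering the pair frees one leaving ligand, so take c leaving ligand as 0.100 M. Set aside further exchange: the second balance puts 0.0798 complex with two exchanged beside each complex with one exchanged.

pair odds = 3.9 × 14.0 × 21 mM / 0.100 M = 11.5

Call this the pair odds: molecules in the pair per molecule of starting complex at balance. The bench rule needs it large against one. Here it is larger, but not by enough to ignore, so correct the rule.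

c complex with one exchanged, share of charge = 7.14% × 11.5 / 12.5 = 6.57%

Expect thermodynamic control, since starting complex at 21 mM of incoming ligand has a pseudo-first-order half-life of 7.68 s by the forward first step, shorter than 6.0 min. Starting complex keeps 8.00% of the charge, so expect level rates, not exhaustion.

The forecast gives forward and back rates have come level and 6.5%, just under my 6.57%; its grounds are that the released ligand “holds the isomer at about 85% of the charge”.

The simulation gives forward and back rates have come level, with 6.53%.

In this flask at 6.00 min, the first step relaxes with a half-life of 0.0532 min, shorter than 6.0 min, and the pair stands to starting complex at 11.8 to one. The neighbour flask, charged with 0.20 M of starting complex, holds 0.219 M of leaving ligand at 6.00 min, which puts its pair odds at 5.24, the corrected rule at 6.00%, and the neighbour flask itself at 5.98%.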